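The pyran rings A and B of the target share the bond C-b–C-c (C-a, C-b: the CH carbons bearing quinolones A and B), and their oxygens O4(A) and O4(B) stand on the neighbouring carbons C-c (ring-fusion OCH) and C-q (CMe2). This vicinal pattern is disconnected to a cis-dihydrofuro[3,2-c]quinolinone in which O4(B) is still bonded to C-c, C-q is a tertiary carbinol, and C-a carries quinolone A with its free 4-OH. In one operation the key step shifts O4(B) from C-c to C-q through an oxiranium ion (furan becomes pyran B) while O4(A) opens that ion at C-c with inversion (pyran A). The precursor comes from a meso bis-quinolone diene by desymmetrising epoxidation.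

Key step: step 7

Labels: C-a = CH carrying the 2-methylprop-1-enyl group and quinolone A; C-b = CH carrying quinolone B; C-c = ring-fusion OCH; C-q = CMe2; O4(A), O4(B) = the enol oxygens at C4 of quinolones A and B.
Remark 1: 3-substituted 4-hydroxyquinolin-2-ones are hydroxylated at C3 by peroxy reagents in base, so both enol oxygens are carried as allyl ethers through the dioxirane epoxidation.
Remark 2: the double Claisen step is not expected to discriminate the meso from the racemic diester; the meso series is secured by isolating crystalline 8.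
Remark 3 (assumption): the L-fructose-derived Shi ketone is taken to give the (S)-epoxide of an R–CH=CMe2 alkene, the mirror image of the (R)-epoxide given by the D-fructose-derived ketone.

Step 1
Reactants: 1 2,7-dimethylocta-3,5-diyne-2,7-diol
Product: 2 (3E,5E)-2,7-dimethylocta-3,5-diene-2,7-diol
Conditions: LiAlH4 (3 equiv), THF, 66 °C; H2O then aq. NaOH work-up
Reagents that add atoms: none
Why: Alkoxide-directed trans-hydroalumination of both propargylic alkoxide units, the standard LiAlH4 reduction of propargylic alcohols to E-allylic alcohols, should give the E,E-diene and creates no stereocentre.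

Step 2
Reactants: 2 (3E,5E)-2,7-dimethylocta-3,5-diene-2,7-diol; 3 triethyl orthoacetate
Product: 5 diethyl (3R,4S)-3,4-bis(2-methylprop-1-en-1-yl)hexanedioate (meso; racemic diastereomer also formed), via mono-Claisen hydroxy ester 4 (not isolated)
Conditions: MeC(OEt)3 (10 equiv), EtCO2H (catalytic), 135 °C, EtOH distilled off
Reagents that add atoms: none
Why: Johnson–Claisen orthoester rearrangement, in which each tertiary allylic hydroxyl exchanges into a mixed ketene acetal whose chair [3,3] shift delivers CH2CO2Et first to C4 and then to C5 and turns each CMe2–O terminus into a 2-methylprop-1-enyl group, so the constitution is certain, whereas the second shift has no strong facial bias and the meso (3R,4S) diester needed is expected alongside its racemic diastereomer, from which it is freed at the stage of 8.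

Step 3
Reactants: 5 diethyl (3R,4S)-3,4-bis(2-methylprop-1-en-1-yl)hexanedioate (as the mixture from step 2); 6 N-methylisatoic anhydride (1-methyl-2H-3,1-benzoxazine-2,4(1H)-dione)
Product: 8 3,3'-[(4R,5S)-2,7-dimethylocta-2,6-diene-4,5-diyl]bis(4-hydroxy-1-methylquinolin-2(1H)-one) (meso diene), via bis(amino keto ester) 7 (not isolated)
Conditions: 5 added to LiN(iPr)2 (4.4 equiv), THF, −78 °C; 6 (2.2 equiv), −78 → 25 °C; AcOH; PhMe, 110 °C; fractional crystallisation
Reagents that add atoms: none
Why: Isatoic-anhydride annulation to 4-hydroxyquinolin-2-ones, in which each ester enolate of the preformed bis-enolate (formed first so that Dieckmann closure of the adipate is suppressed) is C-acylated at the C4 carbonyl of 6, CO2 is lost on acidification and the freed N-methylaniline nitrogen closes the lactam onto the ester on heating; C-a and C-b lie beta to the esters and are untouched, and the meso diastereomer should be separable from the racemic one by crystallisation and recognisable by a single peak on a chiral HPLC phase.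

Step 4
Reactants: 8 3,3'-[(4R,5S)-2,7-dimethylocta-2,6-diene-4,5-diyl]bis(4-hydroxy-1-methylquinolin-2(1H)-one)
Product: 9 3,3'-[(4R,5S)-2,7-dimethylocta-2,6-diene-4,5-diyl]bis[1-methyl-4-(prop-2-en-1-yloxy)quinolin-2(1H)-one]
Conditions: allyl bromide (2.6 equiv), Cs2CO3 (3 equiv), DMF, 25 °C
Reagents that add atoms: allyl bromide, C=CCBr
Why: Williamson O-alkylation of the caesium quinolonates, directed to oxygen because C3 already carries a branched substituent, masks the enolic oxygens against C3-hydroxylation by peroxymonosulfate in step 5 and involves no stereocentre.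

Step 5
Reactants: 9 3,3'-[(4R,5S)-2,7-dimethylocta-2,6-diene-4,5-diyl]bis[1-methyl-4-(prop-2-en-1-yloxy)quinolin-2(1H)-one]
Product: 10 3,3'-[(1S,2R)-1-[(2S)-3,3-dimethyloxiran-2-yl]-4-methylpent-3-ene-1,2-diyl]bis[1-methyl-4-(prop-2-en-1-yloxy)quinolin-2(1H)-one]
Conditions: L-fructose-derived Shi ketone [1,2:4,5-di-O-isopropylidene-β-L-erythro-2,3-hexodiulo-2,6-pyranose, C12H18O6] (0.3 equiv), KHSO5 (as 2KHSO5·KHSO4·K2SO4, limiting), K2CO3, Bu4NHSO4 (catalytic), MeCN–CH2(OMe)2–aq. Na2B4O7 buffer (pH 10.5), 0 °C; chromatography, unreacted 9 recycled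
Reagents that add atoms: potassium peroxymonosulfate (KHSO5), [K+].[O-]S(=O)(=O)OO
Why: Shi asymmetric epoxidation, in which the dioxirane of the L-fructose-derived ketone transfers oxygen through the spiro transition state to give the (S)-configured CH carbon of an R–CH=CMe2 alkene, and of the two enantiotopic arms of meso 9 the one on the (5S)-carbon is the matched one because its catalyst-preferred face is also the face anti to the neighbouring CH(quinolonyl)(alkenyl) branch in the conformer with the allylic C–H eclipsing the alkene (minimal 1,3-allylic strain), so catalyst control fixes C-c and matched arm selection fixes it relative to C-a and C-b, the mismatched mono-epoxide and any bis-epoxide being removed by chromatography, while the allyl ether alkenes and the push–pull C3=C4 bonds are too little substituted or too electron-poor to compete.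

Step 6
Reactants: 10 3,3'-[(1S,2R)-1-[(2S)-3,3-dimethyloxiran-2-yl]-4-methylpent-3-ene-1,2-diyl]bis[1-methyl-4-(prop-2-en-1-yloxy)quinolin-2(1H)-one]
Product: 12 (2R,3S)-2-(2-hydroxypropan-2-yl)-3-[(1R)-1-(4-hydroxy-1-methyl-2-oxo-1,2-dihydroquinolin-3-yl)-3-methylbut-2-en-1-yl]-5-methyl-2,3-dihydrofuro[3,2-c]quinolin-4(5H)-one, via free epoxy bis-quinolone 11 (not isolated)
Conditions: Pd(PPh3)4 (5 mol %), morpholine (6 equiv), THF, 25 → 45 °C
Reagents that add atoms: none
Why: Tsuji–Trost deallylation by zerovalent palladium with morpholine as allyl acceptor frees both quinolonates under mild base, and O4(B) then opens the adjacent epoxide at the secondary carbon C-c in the 5-exo-tet mode with inversion ((S)-epoxide to (2R)), the known way in which 3-(2,3-epoxy-3-methylbutyl)-4-hydroxyquinolin-2-ones close to hydroxyisopropyl-dihydrofuroquinolones and a faster closure than the 6-exo alternative through O4(A), so that the cis-2,3-dihydrofuran follows from the epoxide configuration set in step 5.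

Step 7
Reactants: 12 (2R,3S)-2-(2-hydroxypropan-2-yl)-3-[(1R)-1-(4-hydroxy-1-methyl-2-oxo-1,2-dihydroquinolin-3-yl)-3-methylbut-2-en-1-yl]-5-methyl-2,3-dihydrofuro[3,2-c]quinolin-4(5H)-one
Product: 14 target CNP0107253.2 (cis-fused bis-pyranoquinolinone; C-a R; C-b S; C-c S), via oxiranium ion 13 (not isolated)
Conditions: BF3·OEt2 (3 equiv), 2,6-di-tert-butylpyridine (3 equiv), CH2Cl2 (0.01 M), −40 → 0 °C; aq. NaHCO3
Reagents that add atoms: none
Why: Proposed new method: BF3 complexation turns the tertiary hydroxyl on C-q into a leaving group, and the lone pair of the ring oxygen O4(B), anti to the departing C-q–O bond, assists ionisation to the oxiranium ion 13 in which O4(B) bridges C-c and C-q. The closest known reaction type is the acid-, SOCl2- or DAST-induced 1,2-oxygen shift of 2-(2-hydroxypropan-2-yl)-2,3-dihydrobenzofurans and dihydrofuroquinolones to 3-substituted 2,2-dimethylpyrans, in which an external nucleophile opens the same oxiranium ion at the secondary carbon; here the enolic O4(A)–H takes that role. Pyran B arises by ring expansion (3-exo-tet bridging of O4(B) to C-q, then cleavage of O4(B)–C-c), and pyran A by 6-exo-tet opening of the three-membered ring at C-c by O4(A). C-c is the only stereocentre changed: backside attack anti to the bridging oxygen inverts it (R in 12, S in 14), and because C-a and C-q are cis on the dihydrofuran the O4(A) arm lies gauche to that trajectory, so the cis ring fusion follows from the substrate while C-a and C-b are untouched. The step needs attack at C-c and not at C-q (secured by ring size, six against seven), closure through O4 and not through the amide oxygen O2 (BF3 sits on the C2 carbonyls), and neither proton-initiated addition of O4(A)–H to the 2-methylprop-1-enyl group nor E1 loss to an isopropenyl group (the hindered pyridine takes up the acid without binding BF3, and the temperature is kept low).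

Compound list
1 | 2,7-dimethylocta-3,5-diyne-2,7-diol | CC(C)(O)C#CC#CC(C)(C)O | starting material
2 | (3E,5E)-2,7-dimethylocta-3,5-diene-2,7-diol | CC(C)(O)/C=C/C=C/C(C)(C)O | intermediate
3 | triethyl orthoacetate | CC(OCC)(OCC)OCC | starting material
4 | ethyl (4E)-6-hydroxy-6-methyl-3-(2-methylprop-1-en-1-yl)hept-4-enoate (racemic; mono-Claisen hydroxy ester) | CCOC(=O)CC(C=C(C)C)/C=C/C(C)(C)O | intermediate
5 | diethyl (3R,4S)-3,4-bis(2-methylprop-1-en-1-yl)hexanedioate (meso; formed together with its racemic diastereomer) | CCOC(=O)C[C@@H](C=C(C)C)[C@@H](C=C(C)C)CC(=O)OCC | intermediate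
6 | N-methylisatoic anhydride (1-methyl-2H-3,1-benzoxazine-2,4(1H)-dione) | CN1C(=O)OC(=O)c2ccccc12 | starting material
7 | diethyl 2,5-bis[2-(methylamino)benzoyl]-3,4-bis(2-methylprop-1-en-1-yl)hexanedioate (meso 3,4-core shown; mixture at C2 and C5) | CCOC(=O)C(C(=O)c1ccccc1NC)[C@@H](C=C(C)C)[C@@H](C=C(C)C)C(C(=O)c1ccccc1NC)C(=O)OCC | intermediate
8 | 3,3'-[(4R,5S)-2,7-dimethylocta-2,6-diene-4,5-diyl]bis(4-hydroxy-1-methylquinolin-2(1H)-one) (meso bis-quinolone diene) | CC(C)=C[C@@H](c1c(O)c2ccccc2n(C)c1=O)[C@H](C=C(C)C)c1c(O)c2ccccc2n(C)c1=O | intermediate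
9 | 3,3'-[(4R,5S)-2,7-dimethylocta-2,6-diene-4,5-diyl]bis[1-methyl-4-(prop-2-en-1-yloxy)quinolin-2(1H)-one] (meso bis-allyl ether) | CC(C)=C[C@@H](c1c(OCC=C)c2ccccc2n(C)c1=O)[C@H](C=C(C)C)c1c(OCC=C)c2ccccc2n(C)c1=O | intermediate
10 | 3,3'-[(1S,2R)-1-[(2S)-3,3-dimethyloxiran-2-yl]-4-methylpent-3-ene-1,2-diyl]bis[1-methyl-4-(prop-2-en-1-yloxy)quinolin-2(1H)-one] (mono-epoxide on the C-b arm) | CC(C)=C[C@@H](c1c(OCC=C)c2ccccc2n(C)c1=O)[C@H]([C@@H]1OC1(C)C)c1c(OCC=C)c2ccccc2n(C)c1=O | intermediate
11 | 3,3'-[(1S,2R)-1-[(2S)-3,3-dimethyloxiran-2-yl]-4-methylpent-3-ene-1,2-diyl]bis(4-hydroxy-1-methylquinolin-2(1H)-one) (free epoxy bis-quinolone, present as its morpholinium salt) | CC(C)=C[C@@H](c1c(O)c2ccccc2n(C)c1=O)[C@H]([C@@H]1OC1(C)C)c1c(O)c2ccccc2n(C)c1=O | intermediate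
12 | (2R,3S)-2-(2-hydroxypropan-2-yl)-3-[(1R)-1-(4-hydroxy-1-methyl-2-oxo-1,2-dihydroquinolin-3-yl)-3-methylbut-2-en-1-yl]-5-methyl-2,3-dihydrofuro[3,2-c]quinolin-4(5H)-one (cis-dihydrofuran, precursor of the key step) | CC(C)=C[C@@H](c1c(O)c2ccccc2n(C)c1=O)[C@H]1c2c(c3ccccc3n(C)c2=O)O[C@H]1C(C)(C)O | intermediate
13 | oxiranium ion from 12: O4(B) bonded to C4(B), C-c and C-q (three-membered ring O4(B)–C-c–C-q fused to the dihydrofuran), hydroxytrifluoroborate counter-ion | CC(C)=C[C@@H](c1c(O)c2ccccc2n(C)c1=O)[C@H]1c2c(c3ccccc3n(C)c2=O)[O+]4[C@H]1C4(C)C.O[B-](F)(F)F | intermediate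
14 | target CNP0107253.2: cis-fused bis(N-methylpyrano[3,2-c]quinolin-5-one); pyran A = O4(A)–C4(A)–C3(A)–C-a–C-b–C-c with the 2-methylprop-1-enyl group on C-a (R); pyran B = O4(B)–C4(B)–C3(B)–C-b–C-c–C-q with the gem-dimethyl group on C-q; C-b (S), C-c (S) | CC(C)=C[C@H]1c2c(c3ccccc3n(C)c2=O)O[C@H]2[C@@H]1c1c(c3ccccc3n(C)c1=O)OC2(C)C | target

Total step count: 7. Longest linear sequence: 7 steps (1 to 14).

Steps most likely to fail

Step 7 (proposed new method). What may go wrong: ionisation without participation of O4(B), leading to E1 loss to an isopropenyl group or to capture of the open tertiary cation, and proton-initiated addition of O4(A)–H to the 2-methylprop-1-enyl group. The fallback uses known reaction types, sets out from 12 and returns at 14. The acidic O4(A)–H is sulfonylated selectively (TsCl, Et3N, CH2Cl2, 0 °C) to give the 4-tosyloxyquinolone derivative of 12 F1. The established acid-promoted 1,2-oxygen shift with water as external nucleophile (H2SO4, aqueous dioxane, 50 °C) should then give the ring-expanded cis-3-hydroxy-2,2-dimethylpyranoquinolinone F2, with C-c inverted and O4(B) on C-q. NaH in THF (0 → 25 °C) closes pyran A by intramolecular addition–elimination of the C-c alkoxide at C4(A) with loss of tosylate and retention at C-c, giving 14. In this variant the ring-A oxygen comes from water and the C-c–O bond is not broken in the last operation.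

Step 5. What may go wrong: insufficient discrimination between the two enantiotopic arms (the mismatched arm competing), or slow oxygen transfer to the hindered alkenes while the ketone decomposes. The fallback replaces catalytic desymmetrisation by resolution, sets out from 8 and returns at 12, so steps 4 to 6 are not needed. Buffered peracid epoxidation of unprotected 8 (mCPBA 1 equiv, NaHCO3, CH2Cl2, 0 °C) follows the substrate bias alone and closes in the flask, as known for 3-prenyl-4-hydroxyquinolin-2-ones. It should give racemic 12, that is 12 together with its enantiomer ent-12 F3. Any trans-dihydrofuran diastereomer is removed on silica, and preparative HPLC on a chiral stationary phase (amylose tris(3,5-dimethylphenylcarbamate)) then delivers 12.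

Step 3. What may go wrong: Dieckmann closure of the adipate before both enolates are formed, or incomplete second acylation and lactamisation. The fallback forms the amide first and the C3–C4 bond last, sets out from 5 and returns at 8. Saponification (LiOH, aqueous THF) gives the diacid F4. (COCl)2 with catalytic DMF gives the bis(acid chloride) F5. N-Acylation of methyl 2-(methylamino)benzoate (pyridine, CH2Cl2) gives the bis-amide F6. KOtBu in THF then effects the Dieckmann-type condensation of each amide enolate onto its aryl ester, and 8 is isolated by crystallisation as in step 3.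

Further compounds
F1 | step 7 | (2R,3S)-2-(2-hydroxypropan-2-yl)-5-methyl-3-[(1R)-3-methyl-1-[1-methyl-2-oxo-4-(tosyloxy)-1,2-dihydroquinolin-3-yl]but-2-en-1-yl]-2,3-dihydrofuro[3,2-c]quinolin-4(5H)-one | CC(C)=C[C@@H](c1c(OS(=O)(=O)c2ccc(C)cc2)c2ccccc2n(C)c1=O)[C@H]1c2c(c3ccccc3n(C)c2=O)O[C@H]1C(C)(C)O
F2 | step 7 | (3S,4S)-3-hydroxy-2,2,6-trimethyl-4-[(1R)-3-methyl-1-[1-methyl-2-oxo-4-(tosyloxy)-1,2-dihydroquinolin-3-yl]but-2-en-1-yl]-3,4-dihydro-2H-pyrano[3,2-c]quinolin-5(6H)-one | CC(C)=C[C@@H](c1c(OS(=O)(=O)c2ccc(C)cc2)c2ccccc2n(C)c1=O)[C@H]1c2c(c3ccccc3n(C)c2=O)OC(C)(C)[C@H]1O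
F3 | step 5 | ent-12, (2S,3R)-2-(2-hydroxypropan-2-yl)-3-[(1S)-1-(4-hydroxy-1-methyl-2-oxo-1,2-dihydroquinolin-3-yl)-3-methylbut-2-en-1-yl]-5-methyl-2,3-dihydrofuro[3,2-c]quinolin-4(5H)-one (formed with 12 as the racemate) | CC(C)=C[C@H](c1c(O)c2ccccc2n(C)c1=O)[C@@H]1c2c(c3ccccc3n(C)c2=O)O[C@@H]1C(C)(C)O
F4 | step 3 | (3R,4S)-3,4-bis(2-methylprop-1-en-1-yl)hexanedioic acid (meso; with its racemic diastereomer) | OC(=O)C[C@@H](C=C(C)C)[C@@H](C=C(C)C)CC(=O)O
F5 | step 3 | (3R,4S)-3,4-bis(2-methylprop-1-en-1-yl)hexanedioyl dichloride | ClC(=O)C[C@@H](C=C(C)C)[C@@H](C=C(C)C)CC(=O)Cl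
F6 | step 3 | dimethyl 2,2'-{[(3R,4S)-3,4-bis(2-methylprop-1-en-1-yl)hexanedioyl]bis(methylazanediyl)}dibenzoate | COC(=O)c1ccccc1N(C)C(=O)C[C@@H](C=C(C)C)[C@@H](C=C(C)C)CC(=O)N(C)c1ccccc1C(=O)OC
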